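**Plan**

1. Retrosynthesis: the bond between the two inner CH carbons of the E,E-diene is cut first (Suzuki–Miyaura), giving oxanyl alkenylboronate 11 and cyclohexyl alkenyl iodide 20. In 11 the oxane is then opened at O1–C2 and C3–Br, back to an oxolane carbinol (7).
2. Forward, oxane half: geraniol → (S)-dehydrolinalool 5 → 2,5-trans oxolane 7 → bromo-oxane 10 by a 5 → 6 ring expansion → boronate 11.
3. Forward, cyclohexane half: (R)-limonene → methyl ketone → alkyne → E-alkenyl iodide 18 → cis-bromohydrin 20; the diene is joined last.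
4. Enabling feature: in 7 the oxolane oxygen is vicinal to the tertiary carbinol carbon (ring O–CH–C(CH3)2–OH). The future oxane atoms C-2 and C-3 are thus the two carbons of a latent three-membered oxonium ring, so O can pass from C-3 to C-2 while bromide enters C-3.
5. Stereochemistry: oxane C-6 comes from Sharpless epoxidation of geraniol; C-3 from Shi epoxidation followed by two stereospecific inversions. Cyclohexane C-4 comes from (R)-limonene; C-1 and C-2 from trans-diaxial hydroxyselenation and an invertive Se → Br exchange. Both alkene geometries come from syn carbo- and hydrometalation.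

Key step: step 5

Remark on the chemistry (assumption): the D-fructose-derived Shi ketone is taken to deliver the 6R epoxide of 5, as with other 2-methylalk-2-enes; if the sense were opposite, the enantiomeric ketone would be used.

**Route**

Step 1
Reactants: 1 geraniol
Product: 2 [(2S,3S)-3-methyl-3-(4-methylpent-3-en-1-yl)oxiran-2-yl]methanol
Conditions: Ti(OiPr)4 (5 mol %), L-(+)-diethyl tartrate (7 mol %), t-BuOOH, 4 Å MS, CH2Cl2, −20 °C
Reagents that add atoms: tert-butyl hydroperoxide, CC(C)(C)OO
Why: Sharpless asymmetric epoxidation of the allylic alcohol, in which the L-(+)-tartrate catalyst delivers oxygen to the face that gives the 2S,3S epoxide, so that C-3 (the later quaternary C-6 of the oxane) is set by the reagent.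

Step 2
Reactants: 2 [(2S,3S)-3-methyl-3-(4-methylpent-3-en-1-yl)oxiran-2-yl]methanol
Product: 3 (2R,3S)-2-(chloromethyl)-3-methyl-3-(4-methylpent-3-en-1-yl)oxirane
Conditions: PPh3, CCl4, reflux
Reagents that add atoms: tetrachloromethane, ClC(Cl)(Cl)Cl
Why: Appel chlorination of the primary alcohol under neutral conditions, which leaves the epoxide and both stereocentres untouched (the descriptor at C-2 changes only because CH2Cl now outranks the ring carbon).

Step 3
Reactants: 3 (2R,3S)-2-(chloromethyl)-3-methyl-3-(4-methylpent-3-en-1-yl)oxirane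
Product: 5 (3S)-3,7-dimethyloct-6-en-1-yn-3-ol, via chloroalkenyl alkoxide 4 (not isolated)
Conditions: n-BuLi (3.2 equiv), THF, −40 → −20 °C; then H2O
Reagents that add atoms: none
Why: base-induced double elimination of a 2,3-epoxy chloride to a propargylic alcohol (deprotonation at C-1 opens the epoxide to the chloroalkenyl alkoxide 4, loss of HCl then gives the acetylide), in which the C-3–O bond is never broken so that the S configuration is kept.

Step 4
Reactants: 5 (3S)-3,7-dimethyloct-6-en-1-yn-3-ol
Product: 7 2-[(2S,5S)-5-ethynyl-5-methyloxolan-2-yl]propan-2-ol, via epoxy alkynol 6 (not isolated)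
Conditions: D-fructose-derived Shi ketone (30 mol %), KHSO5 (as Oxone), K2CO3, Bu4NHSO4, MeCN/CH2(OMe)2/aq. Na2B4O7 buffer, 0 °C; then camphorsulfonic acid (10 mol %), CH2Cl2, 0 °C
Reagents that add atoms: potassium peroxymonosulfate, [K+].[O-]S(=O)(=O)OO
Why: Shi asymmetric epoxidation attacks only the electron-rich trisubstituted alkene and should give the 6R epoxide 6 under reagent control, and acid-catalysed 5-exo-tet opening by the tertiary hydroxyl at the secondary epoxide carbon (as with 6,7-epoxylinalool) inverts that carbon, giving the 2,5-trans oxolane with 2S configuration.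

Step 5
Reactants: 7 2-[(2S,5S)-5-ethynyl-5-methyloxolan-2-yl]propan-2-ol
Product: 10 (3R,6S)-3-bromo-6-ethynyl-2,2,6-trimethyloxane, via bicyclic oxonium bromide 8 (not isolated), via tertiary bromide 9 (not isolated)
Conditions: Me3SiBr (2 equiv), CH2Cl2, −20 → 0 °C; then ZnBr2 (10 mol %), MeNO2, 25 °C
Reagents that add atoms: bromotrimethylsilane, C[Si](C)(C)Br
Why: Proposed new method: Me3SiBr turns the tertiary hydroxyl into a leaving group whose departure is assisted by the ring oxygen (3-exo-tet closure of O onto the carbinol carbon), giving the 1-oxoniabicyclo[3.1.0]hexane ion pair 8; bromide should return first at the tertiary carbon to give 9, but 9 re-ionises readily under ZnBr2, whereas attack at the secondary ring-fusion carbon (SN2, anti to the C–O+ bond shared by both rings) gives oxane 10, a secondary bromide that no longer ionises easily, so 10 should accumulate with release of five-membered-ring strain. The closest known reactions are the zinc-acetate-mediated ring expansion of oxolan-2-ylcarbinyl sulfonates to 3-acyloxyoxanes through the same kind of bicyclic oxonium ion, the 2-(chloromethyl)pyrrolidine to 3-chloropiperidine rearrangement through aziridinium ions, and the dyotropic 1,2-interchange in vicinal dibromides; a bromide nucleophile with a tertiary carbinol centre has not been shown. The oxane is closed as a 5 → 6 ring expansion in which the carbinol carbon (C-2) is inserted between O-1 and C-3. The only new stereocentre, C-3, is controlled by the Shi-derived C–O centre of 7 through one stereospecific inversion (S in 7 → R in 10, the same outcome by an oxonium or a bromonium pathway), and C-6 is not touched. The step needs regioselectivity between the two carbons of the oxonium ring and suppression of HBr loss and of a 1,2-hydride shift to an oxocarbenium ion; the reversibility of tertiary C–Br formation, the non-basic bromide-rich medium, and the ethynyl (not vinyl) group at C-6, which keeps the C-6–O bond from ionising and is small enough to sit axial in 10, are meant to secure this.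

Step 6
Reactants: 10 (3R,6S)-3-bromo-6-ethynyl-2,2,6-trimethyloxane
Product: 11 2-{(E)-2-[(2S,5R)-5-bromo-2,6,6-trimethyloxan-2-yl]ethenyl}-4,4,5,5-tetramethyl-1,3,2-dioxaborolane
Conditions: pinacolborane (1.5 equiv), Cp2Zr(H)Cl (10 mol %), Et3N (10 mol %), CH2Cl2, 25–40 °C
Reagents that add atoms: pinacolborane, CC1(C)OBOC1(C)C
Why: Cp2Zr(H)Cl-catalysed hydroboration of the terminal alkyne with pinacolborane is a syn addition that places boron on the unhindered terminal carbon, so the E alkenylboronate should form without touching the secondary bromide.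

Step 7
Reactants: 12 (R)-(+)-limonene
Product: 14 1-[(1R)-4-methylcyclohex-3-en-1-yl]ethan-1-one, via exocyclic diol 13 (not isolated)
Conditions: OsO4 (2 mol %), N-methylmorpholine N-oxide (1.05 equiv), acetone/H2O, 0 °C; then NaIO4, THF/H2O, 25 °C
Reagents that add atoms: N-methylmorpholine N-oxide, C[N+]1([O-])CCOCC1; water, O
Why: Upjohn dihydroxylation should take the less hindered 1,1-disubstituted exocyclic alkene of limonene in preference to the trisubstituted ring alkene, and periodate glycol cleavage of 13 then gives the methyl ketone with C-4 untouched.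

Step 8
Reactants: 14 1-[(1R)-4-methylcyclohex-3-en-1-yl]ethan-1-one
Product: 16 (4R)-4-ethynyl-1-methylcyclohex-1-ene, via enol phosphate 15 (not isolated)
Conditions: LiN(iPr)2 (1.1 equiv), THF, −78 °C; ClP(O)(OEt)2, −78 → 25 °C; then LiN(iPr)2 (2.3 equiv), −78 → 25 °C; H2O
Reagents that add atoms: none
Why: conversion of a methyl ketone into a terminal alkyne through its kinetic enol phosphate (the amide base deprotonates the methyl group, and double deprotonation of 15 eliminates diethyl phosphate), which does not enolise toward the stereogenic α-carbon.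

Step 9
Reactants: 16 (4R)-4-ethynyl-1-methylcyclohex-1-ene
Product: 18 (4R)-4-[(E)-1-iodoprop-1-en-2-yl]-1-methylcyclohex-1-ene, via alkenylalane 17 (not isolated)
Conditions: AlMe3 (2 equiv), Cp2ZrCl2 (20 mol %), CH2Cl2, 0 → 25 °C; then I2, THF, −30 → 0 °C
Reagents that add atoms: trimethylaluminium, C[Al](C)C; iodine, II
Why: Negishi zirconium-catalysed carboalumination adds methyl and aluminium syn across the terminal alkyne with aluminium on the terminal carbon, and iodinolysis with retention gives the E trisubstituted alkenyl iodide, the ring alkene being inert.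

Step 10
Reactants: 18 (4R)-4-[(E)-1-iodoprop-1-en-2-yl]-1-methylcyclohex-1-ene
Product: 19 (1S,2S,4R)-4-[(E)-1-iodoprop-1-en-2-yl]-1-methyl-2-(phenylselanyl)cyclohexan-1-ol
Conditions: N-(phenylselanyl)phthalimide (1.1 equiv), H2O (3 equiv), camphorsulfonic acid (10 mol %), CH2Cl2, 25 °C
Reagents that add atoms: N-(phenylselanyl)phthalimide, O=C1N([Se]c2ccccc2)C(=O)c2ccccc12; water, O
Why: anti hydroxyselenation in which the seleniranium ion of the ring alkene is opened by water at the tertiary carbon in the trans-diaxial (Fürst–Plattner) mode with the 4-substituent equatorial, which sets C-1 (OH axial, cis to the side chain) and places selenium axial at C-2, the electron-poor alkenyl iodide being left alone.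

Step 11
Reactants: 19 (1S,2S,4R)-4-[(E)-1-iodoprop-1-en-2-yl]-1-methyl-2-(phenylselanyl)cyclohexan-1-ol
Product: 20 (1S,2R,4R)-2-bromo-4-[(E)-1-iodoprop-1-en-2-yl]-1-methylcyclohexan-1-ol
Conditions: Br2 (1.05 equiv), CH2Cl2, −78 → 0 °C
Reagents that add atoms: bromine, BrBr
Why: bromodeselenation of an alkyl phenyl selenide (bromine adds to selenium and bromide then displaces PhSeBr from carbon with inversion) turns the axial C-2–Se bond into the equatorial C-2–Br bond, so steps 10 and 11 together are a formal syn hydroxybromination that gives the cis-bromohydrin which no anti addition can give.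

Step 12
Reactants: 11 2-{(E)-2-[(2S,5R)-5-bromo-2,6,6-trimethyloxan-2-yl]ethenyl}-4,4,5,5-tetramethyl-1,3,2-dioxaborolane; 20 (1S,2R,4R)-2-bromo-4-[(E)-1-iodoprop-1-en-2-yl]-1-methylcyclohexan-1-ol
Product: 21 (1S,2R,4R)-2-bromo-4-{(2E,4E)-5-[(2S,5R)-5-bromo-2,6,6-trimethyloxan-2-yl]penta-2,4-dien-2-yl}-1-methylcyclohexan-1-ol (CNP0199463.1)
Conditions: Pd(dppf)Cl2 (5 mol %), K3PO4 (3 equiv), THF/H2O (5:1), 40 °C
Reagents that add atoms: none
Why: Suzuki–Miyaura coupling of the alkenyl iodide with the alkenylboronate under zerovalent palladium catalysis proceeds with retention at both sp2 carbons to give the E,E diene, while the secondary alkyl bromides do not undergo oxidative addition and the cis-bromohydrin (Br and OH gauche) cannot close to an epoxide under the mild base.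

**Compound list**

1 | geraniol, (2E)-3,7-dimethylocta-2,6-dien-1-ol | CC(C)=CCC/C(C)=C/CO | starting material
2 | [(2S,3S)-3-methyl-3-(4-methylpent-3-en-1-yl)oxiran-2-yl]methanol | OC[C@@H]1O[C@@]1(C)CCC=C(C)C | intermediate
3 | (2R,3S)-2-(chloromethyl)-3-methyl-3-(4-methylpent-3-en-1-yl)oxirane | ClC[C@@H]1O[C@@]1(C)CCC=C(C)C | intermediate
4 | lithium (3S)-1-chloro-3,7-dimethylocta-1,6-dien-3-olate (alkene geometry not defined) | ClC=C[C@@](C)([O-])CCC=C(C)C.[Li+] | intermediate
5 | (3S)-3,7-dimethyloct-6-en-1-yn-3-ol | C#C[C@@](C)(O)CCC=C(C)C | intermediate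
6 | (3S)-5-[(2R)-3,3-dimethyloxiran-2-yl]-3-methylpent-1-yn-3-ol | C#C[C@@](C)(O)CC[C@H]1OC1(C)C | intermediate
7 | 2-[(2S,5S)-5-ethynyl-5-methyloxolan-2-yl]propan-2-ol (2,5-trans) | C#C[C@]1(C)CC[C@H](O1)C(C)(C)O | intermediate
8 | (2S,5S)-2-ethynyl-2,6,6-trimethyl-1-oxoniabicyclo[3.1.0]hexane bromide | C#C[C@]1(C)CC[C@@H]2[O+]1C2(C)C.[Br-] | intermediate
9 | (2S,5S)-5-(2-bromopropan-2-yl)-2-ethynyl-2-methyloxolane | C#C[C@]1(C)CC[C@H](O1)C(C)(C)Br | intermediate
10 | (3R,6S)-3-bromo-6-ethynyl-2,2,6-trimethyloxane | C#C[C@]1(C)CC[C@@H](Br)C(C)(C)O1 | intermediate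
11 | 2-{(E)-2-[(2S,5R)-5-bromo-2,6,6-trimethyloxan-2-yl]ethenyl}-4,4,5,5-tetramethyl-1,3,2-dioxaborolane | CC1(C)OB(/C=C/[C@]2(C)CC[C@@H](Br)C(C)(C)O2)OC1(C)C | intermediate
12 | (R)-(+)-limonene, (4R)-1-methyl-4-(prop-1-en-2-yl)cyclohex-1-ene | CC(=C)[C@@H]1CCC(C)=CC1 | starting material
13 | 2-[(1R)-4-methylcyclohex-3-en-1-yl]propane-1,2-diol (both C-2 epimers) | CC(O)(CO)[C@@H]1CCC(C)=CC1 | intermediate
14 | 1-[(1R)-4-methylcyclohex-3-en-1-yl]ethan-1-one | CC(=O)[C@@H]1CCC(C)=CC1 | intermediate
15 | diethyl 1-[(1R)-4-methylcyclohex-3-en-1-yl]ethenyl phosphate | C=C(OP(=O)(OCC)OCC)[C@@H]1CCC(C)=CC1 | intermediate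
16 | (4R)-4-ethynyl-1-methylcyclohex-1-ene | C#C[C@@H]1CCC(C)=CC1 | intermediate
17 | dimethyl{(E)-2-[(1R)-4-methylcyclohex-3-en-1-yl]prop-1-en-1-yl}alumane | C/C(=C\[Al](C)C)[C@@H]1CCC(C)=CC1 | intermediate
18 | (4R)-4-[(E)-1-iodoprop-1-en-2-yl]-1-methylcyclohex-1-ene | C/C(=C\I)[C@@H]1CCC(C)=CC1 | intermediate
19 | (1S,2S,4R)-4-[(E)-1-iodoprop-1-en-2-yl]-1-methyl-2-(phenylselanyl)cyclohexan-1-ol | C/C(=C\I)[C@@H]1CC[C@](C)(O)[C@@H]([Se]c2ccccc2)C1 | intermediate
20 | (1S,2R,4R)-2-bromo-4-[(E)-1-iodoprop-1-en-2-yl]-1-methylcyclohexan-1-ol | C/C(=C\I)[C@@H]1CC[C@](C)(O)[C@H](Br)C1 | intermediate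
21 | (1S,2R,4R)-2-bromo-4-{(2E,4E)-5-[(2S,5R)-5-bromo-2,6,6-trimethyloxan-2-yl]penta-2,4-dien-2-yl}-1-methylcyclohexan-1-ol | C/C(=C\C=C\[C@]1(C)CC[C@@H](Br)C(C)(C)O1)[C@@H]1CC[C@](C)(O)[C@H](Br)C1 | target

**Count**

Total steps: 12. Longest linear sequence: 7 (steps 1–6, then step 12); the other branch is 6 (steps 7–11, then step 12).

**Steps most likely to fail**

Step 5 (proposed new method). What may go wrong is poor regioselectivity of bromide return to the oxonium ion (tertiary carbon instead of the ring-fusion carbon), an equilibrium that does not lie far enough on the oxane side, loss of HBr to an isopropenyl oxolane, or a 1,2-hydride shift to an oxocarbenium ion. The fallback sets out from 5 and comes back at 10. Direct bromoetherification of 5 with 2,4,4,6-tetrabromocyclohexa-2,5-dien-1-one in MeNO2 at 0 °C (bromonium ion on the trisubstituted alkene, 6-endo attack of the tertiary hydroxyl at the more substituted carbon) is known chemistry for bishomoallylic tertiary alcohols. It should give 10 together with its C-3 epimer (3S,6S)-3-bromo-6-ethynyl-2,2,6-trimethyloxane F1 and the 5-exo isomer 9. Compound 10 is taken on after chromatographic separation. This gives up the ring expansion and its stereospecificity.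

Step 11. What may go wrong is participation of the antiperiplanar tertiary hydroxyl during departure of the tetravalent selenium group (epoxide formation and reopening with net retention at C-2), or elimination instead of displacement at the hindered carbon. The fallback sets out from 19 and comes back at 20. The tertiary hydroxyl is first masked as a poorly participating ester: trifluoroacetic anhydride and pyridine in CH2Cl2 give (1S,2S,4R)-4-[(E)-1-iodoprop-1-en-2-yl]-1-methyl-2-(phenylselanyl)cyclohexyl trifluoroacetate F2. Br2 in CH2Cl2 then exchanges selenium for bromine with inversion to give (1S,2R,4R)-2-bromo-4-[(E)-1-iodoprop-1-en-2-yl]-1-methylcyclohexyl trifluoroacetate F3. Methanolysis with KHCO3 in MeOH at 0 °C releases 20.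

Step 7. What may go wrong is poor site selectivity of the dihydroxylation (attack on the ring alkene as well) and over-oxidation. The fallback sets out from 12 and comes back at 14. The ring alkene is protected as its epoxide: mCPBA in CH2Cl2 at 0 °C gives (4R)-1-methyl-4-(prop-1-en-2-yl)-7-oxabicyclo[4.1.0]heptane F4. Ozonolysis (O3, CH2Cl2, −78 °C; Me2S) of the remaining isopropenyl group gives 1-[(3R)-6-methyl-7-oxabicyclo[4.1.0]heptan-3-yl]ethan-1-one F5. Deoxygenation of the epoxide with Zn, NaI and NaOAc in AcOH returns the ring alkene in 14.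

**Further compounds**

F1 | step 5 | (3S,6S)-3-bromo-6-ethynyl-2,2,6-trimethyloxane | C#C[C@]1(C)CC[C@H](Br)C(C)(C)O1
F2 | step 11 | (1S,2S,4R)-4-[(E)-1-iodoprop-1-en-2-yl]-1-methyl-2-(phenylselanyl)cyclohexyl trifluoroacetate | C/C(=C\I)[C@@H]1CC[C@](C)(OC(=O)C(F)(F)F)[C@@H]([Se]c2ccccc2)C1
F3 | step 11 | (1S,2R,4R)-2-bromo-4-[(E)-1-iodoprop-1-en-2-yl]-1-methylcyclohexyl trifluoroacetate | C/C(=C\I)[C@@H]1CC[C@](C)(OC(=O)C(F)(F)F)[C@H](Br)C1
F4 | step 7 | (4R)-1-methyl-4-(prop-1-en-2-yl)-7-oxabicyclo[4.1.0]heptane (both epoxide diastereomers) | CC(=C)[C@@H]1CCC2(C)OC2C1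
F5 | step 7 | 1-[(3R)-6-methyl-7-oxabicyclo[4.1.0]heptan-3-yl]ethan-1-one (both epoxide diastereomers) | CC(=O)[C@@H]1CCC2(C)OC2C1
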